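The numbers of this flask stand for no real mixture; what happens was integrated by code.

Within 10 min, at constant temperature, Q passes through Q.G and E.Q.G to J, and the vessels differ in how much Q.G they deliver.

    Q + G → Q.G (k1 = 0.30 L mol⁻¹ s⁻¹)
    E + Q.G → E.Q.G (k2 = 0.043 L mol⁻¹ s⁻¹)
    Z + E.Q.G → J (k3 = 0.037 L mol⁻¹ s⁻¹)

in all of them: G 1.50 equiv; E 1.50 equiv; Z 2.50 equiv
- dusk: Q 0.10 M; a single well-mixed tank run continuously and read at steady state, 10 min in it on average
- dawn: Q 0.10 M; plug flow through a tube for 10 min, no back-mixing; time 10 min
- midnight: Q 0.10 M (fed, over 5.00 min); a stirred flask in which Q is dosed at a steady rate over 5.00 min without added volume, worked up at 10 min; time 10 min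
- autumn: Q 0.10 M; a closed flask charged with all of it at once and left for 10 min; time 10 min

* the set-up with the highest amount of Q.G at the outlet or at the end, in percent of the Q put in ("none" if the first two lie within 2 percentage points) (dusk / dawn / midnight / autumn / none)
* amount of Q.G at the outlet or at the end, in percent of the Q put in, dusk
* amount of Q.G at the outlet or at the end, in percent of the Q put in, dawn
* amount of Q.G at the outlet or at the end, in percent of the Q put in, midnight
* amount of Q.G at the outlet or at the end, in percent of the Q put in, autumn

Q is the limiting reagent, and its balance supplies the tool. Let c be the charged concentration of Q and x that of Q.G. Each Q leaving Q.G takes one E, so in autumn E − Q − x stays at the surplus s, the charged E minus the charged Q, 0.0500 M.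

In autumn x leaves zero at 0.270 M min⁻¹. Against charged E, Q.G has a half-life of 1.79 min; against charged G, Q has one of 0.257 min, which is shorter, so x rises first and falls afterwards. The same balance for G gives Q a mean wait L of 0.610 min, which marks the knee.

Past the knee, with Q neglected, E equals x + s, so dx/dt = −k2·x·(x + s). This integrates to x/(x + s) = [c/(c + s)]·exp(−k2·s·(t − L)). The half-life of the fall therefore lengthens from 1.79 min towards 5.37 min, a slower tail, and x runs towards zero with E towards s.

At 10 min this gives 12.4% for autumn, and the same for dawn, whose slices are closed flasks. In dusk the same balances become two quadratics at steady state, giving Q 0.008652 M and Q.G 28.2%. For midnight, moving the origin of the autumn curve 2.50 min later gives a rougher 18.9%. Dusk is thus reckoned highest.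

The forecast names dusk, with 28.2% in dusk, 12.5% in dawn, 18.8% in midnight and 12.5% in autumn, holding that “plug flow and the closed flask are the same thing kinetically”.

The simulation gives 28.2% in dusk, 12.7% in dawn, 20.7% in midnight and 12.7% in autumn, so dusk leads. In autumn the midpoint of the turnover of step 1 fell at 0.320 min, while Q was still present, and that of step 3 at 4.09 min, with Q.G and E.Q.G feeding it. By 100 min autumn's E stood at 33.3% of its charge, and s is 33.3% of that charge. With 0.600 equiv of E in the autumn flask, s turns into a deficit of E, −0.0400 M, the same line gives 51.8%, and that flask holds 51.9% of Q.G.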